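**Retrosynthetic overview**
1. Leachianone A ⇒ its 4'-O-TBS ether (buffered fluoride, same flask); the B ring is bought as 4-hydroxy-2-methoxybenzaldehyde.
2. Key disconnection: rings C and A are cut in one retro-step (O1–C8a and C4a–C5) to an acyclic δ-hydroxy β-methoxy-enone/1,3-diketone that ends in a tert-butyl β-keto ester.
3. That chain ⇒ Claisen-type union (C8–C8a) of a lavandulyl β-keto ester dianion with an enantiopure 6-aryl δ-lactone, used only as a chiral acyl donor (its ring is opened).
4. Lactone ⇒ aldehyde + Brassard's diene (catalytic asymmetric hetero-Diels–Alder, sets C2); keto ester ⇒ tert-butyl acetoacetate dianion + (S)-lavandulyl iodide ⇐ Evans deconjugative prenylation (sets C2'').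
5. Ring order: sacrificial lactone (opened again) → C ring (dihydropyranone) → A ring (acylketene 6π closure), the last two in one operation; the B ring is never built.

Assumption: the (S)-BINOL–Ti(IV) catalyst gives the 6S lactone with this aldehyde (taken by analogy: the R ligand is assumed to give 6R lactones with simple aryl and alkenyl aldehydes); ee is checked by chiral HPLC and raised by recrystallising 5.

**Step 1**
Reactants: 1 4-hydroxy-2-methoxybenzaldehyde
Product: 2 4-[(tert-butyldimethylsilyl)oxy]-2-methoxybenzaldehyde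
Conditions: TBSCl, imidazole, DMF, 23 °C
Reagents that add atoms: tert-butyldimethylsilyl chloride (TBSCl), CC(C)(C)[Si](C)(C)Cl
Why: Imidazole-promoted O-silylation of a phenol, which leaves the aldehyde untouched and involves no stereocentre.

**Step 2**
Reactants: 2 4-[(tert-butyldimethylsilyl)oxy]-2-methoxybenzaldehyde; 3 Brassard's diene
Product: 5 (6S)-6-[4-(tert-butyldimethylsilyloxy)-2-methoxyphenyl]-4-methoxy-5,6-dihydro-2H-pyran-2-one, via silyl aldol adduct 4 (not isolated)
Conditions: (S)-BINOL/Ti(OiPr)4 (1:1, 10 mol%), 4 Å MS, THF, 0 → 23 °C; then TFA (5 mol%), CH2Cl2, 0 °C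
Reagents that add atoms: none
Why: Catalytic asymmetric hetero-Diels–Alder reaction of Brassard's diene (vinylogous Mukaiyama aldol, then acid-induced lactonisation) in which the BINOL–Ti Lewis acid shields one aldehyde face and so sets the future C2 centre as S.

**Step 3**
Reactants: 6 (S)-4-benzyloxazolidin-2-one; 7 3-methylbut-2-enoyl chloride
Product: 9 (S)-4-benzyl-3-(3-methylbut-2-enoyl)oxazolidin-2-one, via lithium oxazolidinide 8 (not isolated)
Conditions: n-BuLi, THF, −78 °C; then 7, −78 → 0 °C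
Reagents that add atoms: none
Why: N-acylation of a lithiated Evans oxazolidinone by an acid chloride, with no new stereocentre.

**Step 4**
Reactants: 9 (S)-4-benzyl-3-(3-methylbut-2-enoyl)oxazolidin-2-one; 10 1-bromo-3-methylbut-2-ene (prenyl bromide)
Product: 12 (S)-4-benzyl-3-[(2S)-5-methyl-2-(prop-1-en-2-yl)hex-4-enoyl]oxazolidin-2-one, via sodium dienolate 11 (not isolated)
Conditions: NaHMDS (1.1 equiv), THF, −78 °C; then 10, −78 → −40 °C
Reagents that add atoms: none
Why: Evans asymmetric alkylation in its deconjugative form, in which the chelated Z-dienolate is prenylated at the α-carbon on the face opposite the benzyl group; this sets the lavandulyl centre (2S in the imide) and moves the double bond into the isopropenyl position.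

**Step 5**
Reactants: 12 (S)-4-benzyl-3-[(2S)-5-methyl-2-(prop-1-en-2-yl)hex-4-enoyl]oxazolidin-2-one
Product: 13 (S)-lavandulol, (2S)-5-methyl-2-(prop-1-en-2-yl)hex-4-en-1-ol
Conditions: LiBH4, H2O (1.1 equiv), Et2O, 0 °C
Reagents that add atoms: none
Why: Reductive cleavage of the imide by lithium borohydride gives the primary alcohol without touching the alkenes or the α-stereocentre and returns the auxiliary.

**Step 6**
Reactants: 13 (S)-lavandulol
Product: 14 (3S)-3-(iodomethyl)-2,6-dimethylhepta-1,5-diene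
Conditions: PPh3, I2, imidazole, CH2Cl2, 0 → 23 °C
Reagents that add atoms: iodine, II
Why: Appel-type iodination (Garegg–Samuelsson conditions) of a primary alcohol under neutral conditions, where the stereocentre is β to the reacting carbon and is not touched.

**Step 7**
Reactants: 14 (3S)-3-(iodomethyl)-2,6-dimethylhepta-1,5-diene; 15 tert-butyl acetoacetate
Product: 17 tert-butyl (6S)-9-methyl-3-oxo-6-(prop-1-en-2-yl)dec-8-enoate, via acetoacetate dianion 16 (not isolated)
Conditions: 15 (1.5 equiv), NaH, THF, 0 °C; n-BuLi, 0 °C; then 14, 0 → 23 °C; AcOH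
Reagents that add atoms: none
Why: Huckin–Weiler γ-alkylation of a β-keto ester dianion, whose terminal carbanion is reactive enough for SN2 at the β-branched primary iodide, with the stereocentre untouched.

**Step 8**
Reactants: 17 tert-butyl (6S)-9-methyl-3-oxo-6-(prop-1-en-2-yl)dec-8-enoate; 5 (6S)-6-[4-(tert-butyldimethylsilyloxy)-2-methoxyphenyl]-4-methoxy-5,6-dihydro-2H-pyran-2-one
Product: 19 tert-butyl (6E,9S)-9-[4-(tert-butyldimethylsilyloxy)-2-methoxyphenyl]-9-hydroxy-7-methoxy-4-[(2R)-5-methyl-2-(prop-1-en-2-yl)hex-4-en-1-yl]-3,5-dioxonon-6-enoate, via keto ester dianion 18 (not isolated)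
Conditions: 17 (1.2 equiv), LDA (2.4 equiv), THF, −78 → 0 °C; then 5, −78 → −30 °C; AcOH, −78 °C
Reagents that add atoms: none
Why: Claisen-type acylation of the γ-carbanion of the β-keto ester dianion by the lactone carbonyl opens the lactone to an acyclic 1,3-diketone and frees the benzylic hydroxyl with its S configuration intact, because no bond to that carbon is broken (the new CH between the ketones is enolisable and later becomes aromatic C8).

**Step 9**
Reactants: 19 tert-butyl (6E,9S)-9-[4-(tert-butyldimethylsilyloxy)-2-methoxyphenyl]-9-hydroxy-7-methoxy-4-[(2R)-5-methyl-2-(prop-1-en-2-yl)hex-4-en-1-yl]-3,5-dioxonon-6-enoate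
Product: 23 leachianone A, via dihydropyranone 20 (not isolated), via acylketene 21 (not isolated), via silyl ether 22 (not isolated)
Conditions: PPTS (10 mol%), PhMe (5 mM), 23 °C, 3 h; then reflux (110 °C) through 5 Å MS (Soxhlet), 4 h; then 0 °C, TBAF (1.2 equiv), AcOH (1.5 equiv), THF
Reagents that add atoms: none
Why: Proposed new method: mild acid first closes ring C by hemiketalisation of the free hydroxyl onto the C5 ketone with loss of methanol (a vinylogous-ester transposition, closest precedent the acid-induced cyclisation of δ-hydroxy β-alkoxy enones to 2,3-dihydro-4H-pyran-4-ones), which places the ring oxygen next to the lavandulyl-bearing carbon and keeps C2 as S because its C–O bond is never broken; heating then expels tert-butanol from the β-keto ester to give an acylketene (known thermolysis of tert-butyl acetoacetates), whose enol form is a dienylketene that closes ring A by 6π-electrocyclisation onto the nucleophilic α-carbon of the dihydropyranone and tautomerises to the phloroglucinol (closest precedent the final stage of the Danheiser benzannulation and dioxinone-derived ketene aromatisations), and buffered fluoride finally removes the silyl group without opening the flavanone.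

**Compound list**
1 | 4-hydroxy-2-methoxybenzaldehyde | COc1cc(O)ccc1C=O | starting material
2 | 4-[(tert-butyldimethylsilyl)oxy]-2-methoxybenzaldehyde | COc1cc(O[Si](C)(C)C(C)(C)C)ccc1C=O | intermediate
3 | Brassard's diene, (1E)-1,3-dimethoxy-1-(trimethylsilyloxy)buta-1,3-diene | C=C(OC)/C=C(\OC)O[Si](C)(C)C | starting material
4 | methyl (2E,5S)-5-[4-(tert-butyldimethylsilyloxy)-2-methoxyphenyl]-3-methoxy-5-(trimethylsilyloxy)pent-2-enoate (not isolated) | CO/C(=C/C(=O)OC)C[C@H](O[Si](C)(C)C)c1ccc(O[Si](C)(C)C(C)(C)C)cc1OC | intermediate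
5 | (6S)-6-[4-(tert-butyldimethylsilyloxy)-2-methoxyphenyl]-4-methoxy-5,6-dihydro-2H-pyran-2-one | COC1=CC(=O)O[C@H](c2ccc(O[Si](C)(C)C(C)(C)C)cc2OC)C1 | intermediate
6 | (S)-4-benzyloxazolidin-2-one | O=C1N[C@@H](Cc2ccccc2)CO1 | starting material
7 | 3-methylbut-2-enoyl chloride | CC(C)=CC(Cl)=O | starting material
8 | lithium (S)-4-benzyl-2-oxooxazolidin-3-ide (not isolated) | [Li+].O=C1[N-][C@@H](Cc2ccccc2)CO1 | intermediate
9 | (S)-4-benzyl-3-(3-methylbut-2-enoyl)oxazolidin-2-one | CC(C)=CC(=O)N1[C@@H](Cc2ccccc2)COC1=O | intermediate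
10 | 1-bromo-3-methylbut-2-ene (prenyl bromide) | CC(C)=CCBr | starting material
11 | sodium (Z)-dienolate of 9 (not isolated) | [Na+].[O-]/C(=C\C(C)=C)N1[C@@H](Cc2ccccc2)COC1=O | intermediate
12 | (S)-4-benzyl-3-[(2S)-5-methyl-2-(prop-1-en-2-yl)hex-4-enoyl]oxazolidin-2-one | C=C(C)[C@H](CC=C(C)C)C(=O)N1[C@@H](Cc2ccccc2)COC1=O | intermediate
13 | (S)-lavandulol, (2S)-5-methyl-2-(prop-1-en-2-yl)hex-4-en-1-ol | C=C(C)[C@H](CC=C(C)C)CO | intermediate
14 | (3S)-3-(iodomethyl)-2,6-dimethylhepta-1,5-diene | C=C(C)[C@H](CC=C(C)C)CI | intermediate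
15 | tert-butyl acetoacetate (tert-butyl 3-oxobutanoate) | CC(=O)CC(=O)OC(C)(C)C | starting material
16 | sodium lithium dianion of 15 (not isolated) | [Na+].[Li+].C=C([O-])C=C([O-])OC(C)(C)C | intermediate
17 | tert-butyl (6S)-9-methyl-3-oxo-6-(prop-1-en-2-yl)dec-8-enoate | C=C(C)[C@H](CC=C(C)C)CCC(=O)CC(=O)OC(C)(C)C | intermediate
18 | dilithium dianion of 17 (not isolated) | [Li+].[Li+].C=C(C)[C@H](CC=C(C)C)CC=C([O-])C=C([O-])OC(C)(C)C | intermediate
19 | tert-butyl (6E,9S)-9-[4-(tert-butyldimethylsilyloxy)-2-methoxyphenyl]-9-hydroxy-7-methoxy-4-[(2R)-5-methyl-2-(prop-1-en-2-yl)hex-4-en-1-yl]-3,5-dioxonon-6-enoate (C4 epimers and enol forms) | CO/C(=C/C(=O)C(C[C@@H](CC=C(C)C)C(C)=C)C(=O)CC(=O)OC(C)(C)C)C[C@H](O)c1ccc(O[Si](C)(C)C(C)(C)C)cc1OC | intermediate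
20 | tert-butyl (6R)-4-{(2S)-2-[4-(tert-butyldimethylsilyloxy)-2-methoxyphenyl]-4-oxo-3,4-dihydro-2H-pyran-6-yl}-9-methyl-3-oxo-6-(prop-1-en-2-yl)dec-8-enoate (not isolated) | O=C1C=C(C(C[C@@H](CC=C(C)C)C(C)=C)C(=O)CC(=O)OC(C)(C)C)O[C@H](c2ccc(O[Si](C)(C)C(C)(C)C)cc2OC)C1 | intermediate
21 | (6R)-4-{(2S)-2-[4-(tert-butyldimethylsilyloxy)-2-methoxyphenyl]-4-oxo-3,4-dihydro-2H-pyran-6-yl}-9-methyl-6-(prop-1-en-2-yl)deca-1,8-diene-1,3-dione, the acylketene (not isolated) | O=C=CC(=O)C(C[C@@H](CC=C(C)C)C(C)=C)C1=CC(=O)C[C@@H](c2ccc(O[Si](C)(C)C(C)(C)C)cc2OC)O1 | intermediate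
22 | (2S)-2-[4-(tert-butyldimethylsilyloxy)-2-methoxyphenyl]-5,7-dihydroxy-8-[(2R)-5-methyl-2-(prop-1-en-2-yl)hex-4-en-1-yl]-2,3-dihydro-4H-chromen-4-one (not isolated) | C=C(C)[C@H](CC=C(C)C)Cc1c(O)cc(O)c2c1O[C@H](c1ccc(O[Si](C)(C)C(C)(C)C)cc1OC)CC2=O | intermediate
23 | leachianone A, (2S)-5,7-dihydroxy-2-(4-hydroxy-2-methoxyphenyl)-8-[(2R)-5-methyl-2-(prop-1-en-2-yl)hex-4-en-1-yl]-2,3-dihydro-4H-chromen-4-one | C=C(C)[C@H](CC=C(C)C)Cc1c(O)cc(O)c2c1O[C@H](c1ccc(O)cc1OC)CC2=O | target

**Step count and risks**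

Total step count: 9. Longest linear sequence: 7 (steps 3 to 9).

Most likely to fail, first: step 9. It is unprecedented as a whole. The free ketone next to the ester can attack the methoxy-enone and give a γ-pyrone instead of the dihydropyranone. Liberated methanol can trap the ketene. The electron-rich benzylic C–O bond may ionise and erode ee at C2. The fallback masks that ketone in a dioxinone, which is also the ketene source. It sets out from 14: the lithium dienolate of commercial 2,2,6-trimethyl-4H-1,3-dioxin-4-one (LDA, THF–DMPU, −78 °C) is alkylated with 14 to give the lavandulyl dioxinone F1. F1 is deprotonated at its γ-CH2 (LDA) and acylated with lactone 5 to give the acyclic hydroxy enone F2. PPTS at 23 °C closes F2 to the dihydropyranone dioxinone F3; no γ-pyrone can form because the masked oxygen cannot cyclise. Heating F3 at 110 °C expels acetone by retro-[4+2] and gives acylketene 21, where the fallback comes back to the route.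

Second: step 8. The dianion is a strong base and may deprotonate C5 of lactone 5, which triggers E1cB ring opening to a dienoate, or it may add in 1,4 fashion. The fallback replaces the lactone by an acyclic O-silylated ester that cannot ring-open. It sets out from 4: the TFA stage of step 2 is omitted and the silyl aldol adduct 4 is isolated after a non-acidic work-up. Dianion 18 is acylated by the methyl ester of 4 (Claisen condensation, methoxide as leaving group) to give the trimethylsilyl ether F4. Its silyl group falls off on citric acid work-up, and the fallback comes back to the route at 19.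

Third: step 2. The ortho-methoxy, electron-rich aldehyde may react slowly or chelate titanium and give low ee. The fallback sets the same centre by a copper-catalysed vinylogous aldol with a different C4 unit. It sets out from 2: Tol-BINAP–Cu(II) fluoride-catalysed addition of 2,2-dimethyl-6-methylene-4-(trimethylsilyloxy)-4H-1,3-dioxine, with the ligand enantiomer that gives the S carbinol, affords the dioxinone aldol adduct F5. Heating F5 in toluene at 110 °C releases acetone, and the δ-hydroxyl captures the acylketene to give the β-keto δ-lactone F6. O-methylation of F6 (Me2SO4, K2CO3, acetone) comes back to the route at 5.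

**Further compounds**
F1 | step 9 | 2,2-dimethyl-6-[(3S)-6-methyl-3-(prop-1-en-2-yl)hept-5-en-1-yl]-4H-1,3-dioxin-4-one | C=C(C)[C@H](CC=C(C)C)CCC1=CC(=O)OC(C)(C)O1
F2 | step 9 | 6-{(3E,6S)-6-[4-(tert-butyldimethylsilyloxy)-2-methoxyphenyl]-6-hydroxy-4-methoxy-1-[(2R)-5-methyl-2-(prop-1-en-2-yl)hex-4-en-1-yl]-2-oxohex-3-en-1-yl}-2,2-dimethyl-4H-1,3-dioxin-4-one | CO/C(=C/C(=O)C(C[C@@H](CC=C(C)C)C(C)=C)C1=CC(=O)OC(C)(C)O1)C[C@H](O)c2ccc(O[Si](C)(C)C(C)(C)C)cc2OC
F3 | step 9 | 6-{(3R)-1-[(2S)-2-[4-(tert-butyldimethylsilyloxy)-2-methoxyphenyl]-4-oxo-3,4-dihydro-2H-pyran-6-yl]-6-methyl-3-(prop-1-en-2-yl)hept-5-en-1-yl}-2,2-dimethyl-4H-1,3-dioxin-4-one | O=C1C=C(C(C[C@@H](CC=C(C)C)C(C)=C)C2=CC(=O)OC(C)(C)O2)O[C@H](c3ccc(O[Si](C)(C)C(C)(C)C)cc3OC)C1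
F4 | step 8 | tert-butyl (6E,9S)-9-[4-(tert-butyldimethylsilyloxy)-2-methoxyphenyl]-7-methoxy-4-[(2R)-5-methyl-2-(prop-1-en-2-yl)hex-4-en-1-yl]-3,5-dioxo-9-(trimethylsilyloxy)non-6-enoate | CO/C(=C/C(=O)C(C[C@@H](CC=C(C)C)C(C)=C)C(=O)CC(=O)OC(C)(C)C)C[C@H](O[Si](C)(C)C)c1ccc(O[Si](C)(C)C(C)(C)C)cc1OC
F5 | step 2 | 6-{(2S)-2-[4-(tert-butyldimethylsilyloxy)-2-methoxyphenyl]-2-hydroxyethyl}-2,2-dimethyl-4H-1,3-dioxin-4-one | CC1(C)OC(=O)C=C(C[C@H](O)c2ccc(O[Si](C)(C)C(C)(C)C)cc2OC)O1
F6 | step 2 | (6S)-6-[4-(tert-butyldimethylsilyloxy)-2-methoxyphenyl]dihydro-2H-pyran-2,4(3H)-dione | O=C1CC(=O)O[C@H](c2ccc(O[Si](C)(C)C(C)(C)C)cc2OC)C1
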